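Follow the starting material.

all flasks: reagent in the second phase 0.649 M

| run | starting material | remark | time | volume of the second phase over the first |
|---|---|---|---|---|
| epsilon | 0.59 M | the very flask that is asked about, followed so far |  |  |
| alpha | 0.40 M | run made earlier |  |  |
| flask | 0.59 M |  | 3.0 h | 0.50 |

| run | time / min | target / % | idle adduct / % | starting material / % |
|---|---|---|---|---|
| epsilon | 10.0 | 20 | 3 | 74 |
| epsilon | 20.0 | 33 | 1 | 47 |
| epsilon | 25.0 | 29 | 1 | 36 |
| epsilon | 40.0 | 35 | 4 | 24 |
| epsilon | 50.0 | 35 | 1 | 14 |
| alpha | 10.0 | 27 | 3 | 58 |
| alpha | 15.0 | 38 | 2 | 45 |
| alpha | 30.0 | 44 | 2 | 13 |
| alpha | 50.0 | 45 | 5 | 1 |
| alpha | 80.0 | 45 | 5 | 0 |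
| alpha | 120 | 49 | 3 | 0 |

(scatter of a reading: 2 percentage points)

- what is said of target includes product in the second phase and idle adduct
- in the second phase: reagent in the second phase, product in the second phase; everything else is in the first
- charges count per volume of the first phase; a concentration in a rate is the amount of a species over the volume of its own phase; every rate counts per litre of the first phase
- steps thought possible: reagent in the reaction phase <-> reagent in the second phase; target <-> isomer of the product; target -> decomposed product; starting material + reagent in the reaction phase -> target; reagent in the reaction phase + target <-> idle adduct; target <-> product in the second phase
- the earlier runs hold the two phases in the same ratio of volumes as the flask asked about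

- the target and product in the second phase and idle adduct together standing at 3.0 h, as a percentage of the starting material charged
- part of the starting material charged that has reacted at 3.0 h

Starting material is the limiting reagent: in the flask, reagent in the second phase is charged at 1.10 times its amount. So I keep its ledger in fractions of the charge. Two entries can be read: what is left, and the target column, which counts target, product in the second phase and idle adduct together.

The alpha run, with 0% left at 120 min, shows 51.0% standing in neither reading, and that part of the charge I call the gap. By the steps thought possible, it is isomer of the product plus decomposed product, and nobody read those. It is a reading, and each column behind it scatters by 2 percentage points. The epsilon run, this same flask followed to 50.0 min, has a gap of 51.0% with 14% still left.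

Between its first and last readings, the epsilon run shows the starting material falling with a half-life of about 16.7 min. If that pace held, my left entry at 3.0 h is 0.0625%, so I reckon 99.9% reacted. I close the books with the alpha gap, although the alpha run held less starting material and was last read at 120 min, and so I commit to 48.9% in the target column.

The forecast, lower on that column than my figure, gives 43.5% and 97.5%, and says of the alpha plateau: “That looks like target–isomer equilibrium rather than decomposition”.

The flask gives 52.6% in the target column and >99.9% reacted.

    reagent in the reaction phase ⇌ reagent in the second phase, rate k1*([reagent in the reaction phase] - [reagent in the second phase]/K1) per volume of the first phase (partition coefficient = 1.30, kL = 0.0260 min⁻¹)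
    target ⇌ isomer of the product (K = 2.40, k = 0.0880 min⁻¹)
    target → decomposed product (k = 0.00190 min⁻¹)
    starting material + reagent in the reaction phase → target (k = 1.50 M⁻¹ min⁻¹)
    reagent in the reaction phase + target ⇌ idle adduct, settled at all times (K = 1.70 M⁻¹)
    target ⇌ product in the second phase, rate k6*([target] - [product in the second phase]/K6) per volume of the first phase (partition coefficient = 24.0, kL = 0.0110 min⁻¹)

At 3.0 h the flask's gap stands at 47.3%, below what I carried, entered as 40.5% isomer of the product and 6.82% decomposed product. The flask has not come to rest. At 12 h the same flask has a smaller gap, 30.7%, made of 14.6% isomer of the product and 16.1% decomposed product, with the target column at 69.3%. At 30.0 h the gap has grown back to 36.5% and the target column stands at 63.5%, while isomer of the product has shrunk to 10.4% and decomposed product has reached 26.0%.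

The runs were generated by integration with made-up constants; noise was put on by code.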